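## Retrosynthetic overview

- The target is a trans-(2S,3S)-2-aryl-3-methyl-2,3-dihydrobenzofuran. The (E)-propenyl group is attached last by Suzuki coupling at C5–Br, so C5 carries an inert bromine while the heterocycle is made.
- Ring C (the dihydrofuran) is the only ring formed; rings A and B are purchased. It is closed at O1–C2 by a catalytic asymmetric, redox-neutral cycloisomerisation of an achiral, acyclic (E)-2-hydroxy-4'-hydroxy-α-methylstilbene, which sets C3 and C2 in the same operation.
- Enabling feature: C2 is benzylic to ring B and para to the free OH of the 4-hydroxy-3,5-dimethoxyphenyl group, so the C2=C3 alkene is the tautomer of a ring B p-quinone methide with C2 as its exocyclic carbon. O1 sits on C7a of ring A, ortho to C3a, so it is next to C3 for proton relay and placed for five-membered closure on C2.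
- The stilbene comes from a Suzuki coupling (C–I before C–Br) of 4-bromo-2-iodo-6-methoxyphenol with a (Z)-alkenylboronate, itself made by syn-borylcupration of the ring B arylpropyne.

Key step: step 6

Assumption: the sense of induction of the phosphoric acid in step 6 has no direct precedent on this substrate; whichever antipode of TRIP favours the (2S,3S) series is to be used.

## Route

Step 1
Reactants: 1 4-bromo-2-methoxyphenol
Product: 2 4-bromo-2-iodo-6-methoxyphenol
Conditions: NIS (1.05 equiv), TsOH·H2O (5 mol %), MeCN, 0 °C to rt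
Reagents that add atoms: N-iodosuccinimide, O=C1CCC(=O)N1I
Why: Electrophilic aromatic iodination; the hydroxyl directs, its para position carries Br and one ortho position OMe, so iodine should enter the only free ortho position.

Step 2
Reactants: 3 4-bromo-2,6-dimethoxyphenol
Product: 4 (4-bromo-2,6-dimethoxyphenoxy)(tert-butyl)dimethylsilane
Conditions: TBSCl (1.3 equiv), imidazole (2.5 equiv), DMF, rt to 40 °C
Reagents that add atoms: tert-butyldimethylsilyl chloride, CC(C)(C)[Si](C)(C)Cl
Why: Imidazole-promoted silylation masks the syringol OH, which would otherwise consume base and boron reagent in steps 3 and 4, and the silyl ether can later be removed by fluoride without acid.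

Step 3
Reactants: 4 (4-bromo-2,6-dimethoxyphenoxy)(tert-butyl)dimethylsilane
Product: 5 tert-butyl[2,6-dimethoxy-4-(prop-1-yn-1-yl)phenoxy]dimethylsilane
Conditions: propyne (3 equiv), PdCl2(PPh3)2 (3 mol %), CuI (5 mol %), Et3N/THF, 65 °C, sealed tube
Reagents that add atoms: propyne, CC#C
Why: Sonogashira coupling (oxidative addition of the aryl bromide to zerovalent palladium, transmetalation from the copper propynylide, reductive elimination); the electron-rich bromide is the reason for heating.

Step 4
Reactants: 5 tert-butyl[2,6-dimethoxy-4-(prop-1-yn-1-yl)phenoxy]dimethylsilane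
Product: 6 2-[(Z)-1-(4-{[tert-butyl(dimethyl)silyl]oxy}-3,5-dimethoxyphenyl)prop-1-en-2-yl]-4,4,5,5-tetramethyl-1,3,2-dioxaborolane
Conditions: B2pin2 (1.1 equiv), CuCl (5 mol %), P(p-tol)3 (6 mol %), NaOt-Bu (10 mol %), MeOH (2 equiv), THF, rt
Reagents that add atoms: bis(pinacolato)diboron, CC1(C)OB(OC1(C)C)B1OC(C)(C)C(C)(C)O1
Why: Copper-catalysed formal hydroboration (syn-borylcupration, then protonation by MeOH) should put copper on the aryl-bearing carbon and boron on the methyl-bearing carbon, and syn addition places boron trans to the aryl group, the geometry that becomes the (E)-stilbene.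

Step 5
Reactants: 2 4-bromo-2-iodo-6-methoxyphenol; 6 2-[(Z)-1-(4-{[tert-butyl(dimethyl)silyl]oxy}-3,5-dimethoxyphenyl)prop-1-en-2-yl]-4,4,5,5-tetramethyl-1,3,2-dioxaborolane
Product: 8 4-[(E)-2-(5-bromo-2-hydroxy-3-methoxyphenyl)prop-1-en-1-yl]-2,6-dimethoxyphenol, via stilbene silyl ether 7 (not isolated)
Conditions: Pd(dppf)Cl2 (5 mol %), K3PO4 (3 equiv), 1,4-dioxane/H2O 5:1, 60 °C; crude 7, then TBAF/AcOH 1:1 (1.5 equiv), THF, 0 °C; chromatography on Et3N-treated silica
Reagents that add atoms: none
Why: Suzuki–Miyaura coupling with retention of alkene geometry, selective for C–I over C–Br because oxidative addition to the iodide is much faster, followed by fluoride cleavage of the aryl silyl ether under acetate buffering, which keeps the acid-sensitive hydroxystilbene away from acid.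

Step 6
Reactants: 8 4-[(E)-2-(5-bromo-2-hydroxy-3-methoxyphenyl)prop-1-en-1-yl]-2,6-dimethoxyphenol
Product: 10 4-[(2S,3S)-5-bromo-7-methoxy-3-methyl-2,3-dihydro-1-benzofuran-2-yl]-2,6-dimethoxyphenol, via (R)-p-quinone methide 9 (not isolated)
Conditions: TRIP (10 mol %) as the single enantiomer that gives the (2S,3S) product, toluene (0.02 M), 4 Å MS, −20 to 0 °C
Reagents that add atoms: none
Why: Proposed new method: the chiral phosphoric acid, hydrogen-bonded to the ring A hydroxyl that lies ortho to the carbon bearing C3, delivers its proton to C3 of the 4-hydroxystilbene (the aromatic tautomer of a ring B p-quinone methide), and the ion-paired quinone methide 9 is captured at its exocyclic carbon C2 by the same ring A oxygen as the phosphate takes back the phenolic proton, so that O1–C2 forms in a redox-neutral, catalyst-shuttled transfer of H from O1 to C3. The closest known reaction types are the chiral Brønsted acid catalysed intramolecular hydroalkoxylation of alkenes and the phosphoric acid catalysed generation of quinone methides from hydroxystyrenes with enantioselective 1,6-addition. Ring C closes 5-exo-trig onto the exocyclic C=C of 9 (a formal 5-endo-trig hydroalkoxylation of the stilbene, made feasible only by the stepwise path through 9). C3 is set by the face of proton delivery within the chiral ion pair (catalyst control; 3R in 9 and 3S in 10 are the same spatial arrangement, the descriptor changes because C2 gains oxygen), and C2 is set by C3, since closure anti to the C3 methyl gives the trans ring and reversible C2–O ionisation lets any cis isomer drain to trans without touching C3. The step needs protonation at C3 in preference to C2 and ring closure in preference to intermolecular arylation: the syringyl ring (para OH flanked by two OMe) stabilises positive charge at C2 far better than anything else in the molecule, protonation at C2 (ring A o-quinone methide) is reversible and leads nowhere, and bromine blocking the position para to O1 together with high dilution suppresses Friedel–Crafts dimerisation.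

Step 7
Reactants: 10 4-[(2S,3S)-5-bromo-7-methoxy-3-methyl-2,3-dihydro-1-benzofuran-2-yl]-2,6-dimethoxyphenol
Product: 11 Odoratisol A
Conditions: (E)-prop-1-enyl-Bpin (1.5 equiv), Pd(OAc)2 (3 mol %), SPhos (6 mol %), K2CO3 (3 equiv), THF/H2O 10:1, 45 °C
Reagents that add atoms: (E)-4,4,5,5-tetramethyl-2-(prop-1-en-1-yl)-1,3,2-dioxaborolane, C/C=C/B1OC(C)(C)C(C)(C)O1
Why: Suzuki–Miyaura coupling of the aryl bromide with the (E)-alkenylboronate proceeds with retention, so the E geometry comes with the reagent, and the mild carbonate base and low temperature are chosen so that the phenolic dihydrobenzofuran does not reopen and C2 and C3 stay untouched.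

## Compound list

1 | 4-bromo-2-methoxyphenol | COc1cc(Br)ccc1O | starting material
2 | 4-bromo-2-iodo-6-methoxyphenol | COc1cc(Br)cc(I)c1O | intermediate
3 | 4-bromo-2,6-dimethoxyphenol | COc1cc(Br)cc(OC)c1O | starting material
4 | (4-bromo-2,6-dimethoxyphenoxy)(tert-butyl)dimethylsilane | COc1cc(Br)cc(OC)c1O[Si](C)(C)C(C)(C)C | intermediate
5 | tert-butyl[2,6-dimethoxy-4-(prop-1-yn-1-yl)phenoxy]dimethylsilane | CC#Cc1cc(OC)c(O[Si](C)(C)C(C)(C)C)c(OC)c1 | intermediate
6 | 2-[(Z)-1-(4-{[tert-butyl(dimethyl)silyl]oxy}-3,5-dimethoxyphenyl)prop-1-en-2-yl]-4,4,5,5-tetramethyl-1,3,2-dioxaborolane | C/C(B1OC(C)(C)C(C)(C)O1)=C\c1cc(OC)c(O[Si](C)(C)C(C)(C)C)c(OC)c1 | intermediate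
7 | 4-bromo-2-[(E)-1-(4-{[tert-butyl(dimethyl)silyl]oxy}-3,5-dimethoxyphenyl)prop-1-en-2-yl]-6-methoxyphenol | C/C(c1cc(Br)cc(OC)c1O)=C\c1cc(OC)c(O[Si](C)(C)C(C)(C)C)c(OC)c1 | intermediate (not isolated)
8 | 4-[(E)-2-(5-bromo-2-hydroxy-3-methoxyphenyl)prop-1-en-1-yl]-2,6-dimethoxyphenol | C/C(c1cc(Br)cc(OC)c1O)=C\c1cc(OC)c(O)c(OC)c1 | intermediate
9 | 4-[(2R)-2-(5-bromo-2-hydroxy-3-methoxyphenyl)propylidene]-2,6-dimethoxycyclohexa-2,5-dien-1-one | Brc1cc(OC)c(O)c(c1)[C@H](C)C=C1C=C(OC)C(=O)C(OC)=C1 | intermediate (not isolated)
10 | 4-[(2S,3S)-5-bromo-7-methoxy-3-methyl-2,3-dihydro-1-benzofuran-2-yl]-2,6-dimethoxyphenol | Brc1cc(OC)c2c(c1)[C@H](C)[C@@H](c1cc(OC)c(O)c(OC)c1)O2 | intermediate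
11 | Odoratisol A, 2,6-dimethoxy-4-[(2S,3S)-7-methoxy-3-methyl-5-[(E)-prop-1-en-1-yl]-2,3-dihydro-1-benzofuran-2-yl]phenol | C/C=C/c1cc(OC)c2c(c1)[C@H](C)[C@@H](c1cc(OC)c(O)c(OC)c1)O2 | target

## Step count and risks

Total step count: 7. Longest linear sequence: 6 steps (3 → 4 → 5 → 6 → 8 → 10 → 11); step 1 is a one-step branch.

Steps most likely to fail:

**Step 6 (proposed new method).** Proton transfer to C3 may discriminate the two alkene faces poorly. A racemic background cyclisation by adventitious acid may compete. Re-ionisation at C2 followed by loss of the C3 proton may erode the enantiomeric purity, and intermolecular arylation of the quinone methide may give oligomers.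

The fallback uses known chemistry, sets out from 8 and returns at 10. Acetylation of both phenols (Ac2O, pyridine, DMAP, CH2Cl2) should give (E)-stilbene diacetate F1. Iridium-catalysed asymmetric hydrogenation of this α-methylstilbene (H2 50 bar, [Ir(cod)((S)-t-Bu-PHOX)]BArF 2 mol %, CH2Cl2, rt; the ligand enantiomer chosen by analogy with (E)-1,2-diphenylpropene) should give (R)-1,2-diarylpropane diacetate F2. Methanolysis (K2CO3, MeOH, rt) should give (R)-1,2-diarylpropane bisphenol F3. Oxidation with Ag2O (1.2 equiv, CH2Cl2, rt, dark) should convert the syringol selectively into quinone methide 9, which closes 5-exo to 10. C3 then comes from the hydrogenation and C2 from trans-selective closure.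

**Step 7.** Under base and heat the syringyl phenolate may expel the ring A aryloxide (retro-1,6-addition), which opens ring C and allows C2 epimerisation or loss of the C3 proton. Slow oxidative addition to the electron-rich bromide may let protodeboronation of the propenylboronate win.

The fallback sets out from 10 and returns at 11. Silylation (TBSCl, imidazole, DMF) should give bromodihydrobenzofuran silyl ether F4, in which the quinone methide pathway is blocked. Base-free Stille coupling with tributyl[(E)-prop-1-enyl]stannane (Pd(PPh3)4, toluene, 90 °C) should give Odoratisol A silyl ether F5. Buffered fluoride (TBAF/AcOH, THF, 0 °C) should release 11.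

**Step 5.** Oxidative addition into the C–I bond of the electron-rich iodophenoxide may be slow. Protodeboronation of the hindered alkenylboronate and reaction at C–Br could then compete.

The fallback sets out from 2 and returns at 8, and changes from coupling the phenoxide to coupling its neutral silyl ether. Silylation of 2 (TBSCl, imidazole, DMF) should give aryl iodide silyl ether F6. Suzuki coupling with 6 (Pd(OAc)2, SPhos, K3PO4, toluene/H2O, 60 °C) should give bis-silyl (E)-stilbene F7. TBAF/AcOH (3 equiv, THF, 0 °C) should remove both silyl groups to give 8.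

Further compounds
F1 | step 6 | 4-[(E)-2-(2-acetoxy-5-bromo-3-methoxyphenyl)prop-1-en-1-yl]-2,6-dimethoxyphenyl acetate | C/C(c1cc(Br)cc(OC)c1OC(C)=O)=C\c1cc(OC)c(OC(C)=O)c(OC)c1
F2 | step 6 | 4-[(2R)-2-(2-acetoxy-5-bromo-3-methoxyphenyl)propyl]-2,6-dimethoxyphenyl acetate | Brc1cc(OC)c(OC(C)=O)c(c1)[C@H](C)Cc1cc(OC)c(OC(C)=O)c(OC)c1
F3 | step 6 | 4-[(2R)-2-(5-bromo-2-hydroxy-3-methoxyphenyl)propyl]-2,6-dimethoxyphenol | Brc1cc(OC)c(O)c(c1)[C@H](C)Cc1cc(OC)c(O)c(OC)c1
F4 | step 7 | tert-butyl{4-[(2S,3S)-5-bromo-7-methoxy-3-methyl-2,3-dihydro-1-benzofuran-2-yl]-2,6-dimethoxyphenoxy}dimethylsilane | Brc1cc(OC)c2c(c1)[C@H](C)[C@@H](c1cc(OC)c(O[Si](C)(C)C(C)(C)C)c(OC)c1)O2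
F5 | step 7 | tert-butyl{2,6-dimethoxy-4-[(2S,3S)-7-methoxy-3-methyl-5-[(E)-prop-1-en-1-yl]-2,3-dihydro-1-benzofuran-2-yl]phenoxy}dimethylsilane | C/C=C/c1cc(OC)c2c(c1)[C@H](C)[C@@H](c1cc(OC)c(O[Si](C)(C)C(C)(C)C)c(OC)c1)O2
F6 | step 5 | (4-bromo-2-iodo-6-methoxyphenoxy)(tert-butyl)dimethylsilane | COc1cc(Br)cc(I)c1O[Si](C)(C)C(C)(C)C
F7 | step 5 | {4-bromo-2-[(E)-1-(4-{[tert-butyl(dimethyl)silyl]oxy}-3,5-dimethoxyphenyl)prop-1-en-2-yl]-6-methoxyphenoxy}(tert-butyl)dimethylsilane | C/C(c1cc(Br)cc(OC)c1O[Si](C)(C)C(C)(C)C)=C\c1cc(OC)c(O[Si](C)(C)C(C)(C)C)c(OC)c1
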